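**Plan**
- Retrosynthetic cuts, in order: (a) C6–Cl, by anti opening of a 1,6-oxirane with chloride; (b) the benzoate ester bonds at O7 and O2; (c) the oxirane C6–O bond, from the C1 alkoxide and an O6 mesylate; (d) C1–C6 and C2–C3, the two bonds of a [4+2] cycloaddition.
- Enabling feature: in ring C1–C6 the oxygens on C3 and C6 are cis across C4=C5 and the oxygens on C1 and C2 are cis, with C7 on C1. This is the pattern of an adduct of an (E,E)-1,4-dioxygenated butadiene (C3–C6) with a cyclic cis-enediol derivative (a 2-oxo-1,3-dioxole, C1=C2) carrying C7 as an acyl group.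
- Forward order: the dienophile is made from glycerol carbonate (steps 1–3); step 4 closes the cyclohexene, the only carbocycle; steps 5–7 turn O3 into a silyl ether and O6 into a mesylate; step 8 reduces C7, removes the carbonate and closes the oxirane; step 9 benzoylates O7 and O2; step 10 opens the oxirane with HCl and frees O3.
- Stereochemistry: all four stereocentres arise in step 4. Relative configuration comes from suprafacial addition through the imide-endo transition state, absolute configuration from the complex [Cu((S,S)-tBu-box)](SbF6)2 of divalent copper. C6 is then inverted twice (oxirane closure, chloride opening); C1, C2 and C3 are not touched again.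

Key step: step 4

Locants and faces: C1 is the quaternary carbinol carbon, C2 and C3 the next two ring carbons, C4=C5 the alkene, C6 the carbon that ends up bearing chlorine, C7 the carbon on C1. With the ring drawn so that C1→C6 runs clockwise, β is the face toward the viewer (the face of C7) and α the opposite face.

Assumption: dienophile 7 binds copper through both imide carbonyls in the s-cis conformation, as acryloyl oxazolidinones do; the (S,S) ligand is chosen on that basis, and the (R,R) ligand would be used if the opposite sense of induction were found.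

**Step 1**
Reactants: 1 glycerol carbonate (4-(hydroxymethyl)-1,3-dioxolan-2-one; racemic)
Product: 2 2-oxo-1,3-dioxolane-4-carboxylic acid (racemic)
Conditions: TEMPO (cat.), NaBr (cat.), trichloroisocyanuric acid, acetone–H2O, 0 °C → rt
Reagents that add atoms: water, O
Why: Oxoammonium-mediated (TEMPO) oxidation takes the primary alcohol through the aldehyde hydrate to the acid, the cyclic carbonate being stable to the acidic oxidising medium and the stereocentre being of no consequence because it is erased in step 3.

**Step 2**
Reactants: 2 2-oxo-1,3-dioxolane-4-carboxylic acid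
Product: 4 5-chloro-2-oxo-1,3-dioxolane-4-carbonyl chloride (cis/trans mixture), via acid chloride 3 (not isolated)
Conditions: SOCl2, DMF (cat.), 60 °C; evaporate; SO2Cl2, AIBN (cat.), PhCl, 80 °C, stopped short of full conversion; distil
Reagents that add atoms: thionyl chloride, O=S(Cl)Cl; sulfuryl chloride, O=S(=O)(Cl)Cl
Why: Acyl chloride formation is followed by free-radical chain chlorination, the reaction that converts ethylene carbonate into chloroethylene carbonate, in which the electrophilic chlorine atom should prefer the O-bearing C5–H2 to the C4–H next to COCl, and either diastereomer or any 4-chloro isomer leads to the same alkene in step 3.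

**Step 3**
Reactants: 4 5-chloro-2-oxo-1,3-dioxolane-4-carbonyl chloride; 5 3-(trimethylsilyl)oxazolidin-2-one
Product: 7 3-(2-oxo-1,3-dioxole-4-carbonyl)oxazolidin-2-one, via chloro imide 6 (not isolated)
Conditions: CH2Cl2, 0 → 40 °C; then Et3N (1.05 equiv), 0 °C; filter, crystallise under exclusion of moisture
Reagents that add atoms: none
Why: Base-free N-acylation of the N-silyl carbamate by the acid chloride (Me3SiCl leaves) is followed by E1cB dehydrochlorination, C4–H being acidified by the imide carbonyl and chloride leaving from C5, as in the preparation of vinylene carbonate from chloroethylene carbonate, and both stereocentres of 6 are erased.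

**Step 4**
Reactants: 7 3-(2-oxo-1,3-dioxole-4-carbonyl)oxazolidin-2-one; 8 (1E,3E)-buta-1,3-diene-1,4-diyl diacetate
Product: 9 cycloadduct 3-[(3β,6β-diacetoxy-1α,2α-carbonyldioxycyclohex-4-en-1β-yl)carbonyl]oxazolidin-2-one
Conditions: [Cu((S,S)-tBu-box)](SbF6)2 (10 mol %; made in the flask from CuCl2, AgSbF6 and 2,2′-(propane-2,2-diyl)bis[(4S)-4-tert-butyl-4,5-dihydrooxazole], AgCl filtered off), diene in twofold amount, CH2Cl2, 0 °C → rt
Reagents that add atoms: none
Why: Proposed new method: the two imide carbonyls of 7 chelate the cationic divalent copper centre, which lowers the LUMO of C1=C2 so that the weakly nucleophilic diene 8 should add in a concerted, asynchronous [4+2] cycloaddition, suprafacial on both partners, with C2–C3 forming ahead of C1–C6. The closest known reaction types are the copper bis(oxazoline)-catalysed Diels–Alder reactions of acryloyl and 3-acyloxyacryloyl oxazolidinones with 1-acetoxybutadiene and cyclopentadiene and the thermal addition of 8 to vinylene carbonate; a dienophile oxygenated at both alkene carbons has not been used in the catalysed reaction. The cyclohexene ring is closed in the intermolecular [4+2] mode, C1–C6 and C2–C3 being formed in one step and C4=C5 arising from the central diene bond. C3 and C6 become cis because both acetoxy groups are outside substituents of the (E,E)-diene; C1–O and C2–O are cis because they are held in the dioxolone ring; the imide-endo transition state puts C7 on the face of the two acetoxy groups; and the absolute sense follows from the s-cis chelate in the distorted square plane of the (S,S) complex, whose tert-butyl group covers the Si face of C1 so that the diene adds to the Re face. The step needs imide-endo rather than carbonate-endo diastereoselectivity and high facial selectivity, both of which the two-point binding of the acyl oxazolidinone to copper is meant to secure, while the C2-symmetric diene excludes regioisomers.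

**Step 5**
Reactants: 9 cycloadduct
Product: 10 diol 3-[(3β,6β-dihydroxy-1α,2α-carbonyldioxycyclohex-4-en-1β-yl)carbonyl]oxazolidin-2-one
Conditions: HCl (1.25 M in MeOH), 0 °C → rt; evaporate cold
Reagents that add atoms: none
Why: Acid-catalysed transesterification (methanolysis) removes the two secondary acetates while the cyclic carbonate and the N-acyl oxazolidinone should withstand dilute methanolic HCl, whereas a basic deacetylation would open the carbonate and provoke attack of O3 on the imide.

**Step 6**
Reactants: 10 diol
Product: 11 3-[(3β-(tert-butyldimethylsilyloxy)-6β-hydroxy-1α,2α-carbonyldioxycyclohex-4-en-1β-yl)carbonyl]oxazolidin-2-one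
Conditions: TBSOTf (1.0 equiv, slow addition), 2,6-lutidine, CH2Cl2, −78 °C
Reagents that add atoms: tert-butyldimethylsilyl triflate, CC(C)(C)[Si](C)(C)OS(=O)(=O)C(F)(F)F
Why: Kinetic monosilylation should select the allylic hydroxyl on C3, whose neighbour C2 is a methine, over the one on C6, which adjoins the quaternary C1 and is cis to the bulky acyl group, and a silyl triflate at −78 °C with a hindered pyridine base leaves neither time nor a nucleophilic base for acyl transfer to O3.

**Step 7**
Reactants: 11 O3 silyl ether
Product: 12 3-[(3β-(tert-butyldimethylsilyloxy)-6β-(methanesulfonyloxy)-1α,2α-carbonyldioxycyclohex-4-en-1β-yl)carbonyl]oxazolidin-2-one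
Conditions: MsCl, Et3N, CH2Cl2, −20 °C
Reagents that add atoms: methanesulfonyl chloride, CS(=O)(=O)Cl
Why: Mesylation through sulfene reaches the hindered C6 hydroxyl, and the allylic mesylate is stabilised against ionisation by the electron-withdrawing C1–O bond and imide next to it.

**Step 8**
Reactants: 12 O6 mesylate
Product: 15 epoxy diol 1α,6α-epoxy-1β-(hydroxymethyl)-3β-(tert-butyldimethylsilyloxy)cyclohex-4-en-2α-ol, via hydroxymethyl carbonate 13 (not isolated), via triol mesylate 14 (not isolated)
Conditions: LiBH4, MeOH (1 equiv), THF, 0 °C; then MeOH, K2CO3, 0 °C → rt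
Reagents that add atoms: none
Why: Borohydride reduction of the N-acyl oxazolidinone gives the C7 carbinol, methoxide transesterification of the carbonate then frees O1 and O2, and the C1 alkoxide displaces the anti-periplanar O6 mesylate in an intramolecular Williamson (3-exo-tet) closure with inversion at C6, so the oxirane lies on the α face, O2 and O7 being unable to reach the rear of C6 and attack on the fully substituted C1 not being expected.

**Step 9**
Reactants: 15 epoxy diol
Product: 16 [2α-(benzoyloxy)-1α,6α-epoxy-3β-(tert-butyldimethylsilyloxy)cyclohex-4-en-1β-yl]methyl benzoate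
Conditions: BzCl (3 equiv), pyridine, DMAP (cat.), CH2Cl2, 0 °C → rt
Reagents that add atoms: benzoyl chloride, O=C(Cl)c1ccccc1
Why: DMAP-catalysed acylation esterifies the only two free hydroxyls, primary O7 and secondary O2, and the oxirane and silyl ether are inert to the buffered conditions.

**Step 10**
Reactants: 16 epoxide dibenzoate
Product: 18 [(1R,2R,3S,6R)-2-(benzoyloxy)-6-chloro-1,3-dihydroxycyclohex-4-en-1-yl]methyl benzoate (1α-OH 2α-OBz 3β-OH 6β-Cl; CNP0326102.1), via silylated chlorohydrin 17 (not isolated)
Conditions: HCl (2 M in Et2O), CH2Cl2, −30 → 0 °C; then MeOH, rt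
Reagents that add atoms: hydrogen chloride, Cl
Why: Acid-promoted anti opening of the vinyl oxirane by chloride at the allylic carbon C6 (borderline SN2, inversion) returns C6 to the β configuration and leaves the C1 hydroxyl α, the fully substituted C1 being deactivated by its acyloxy-bearing neighbours, and methanolic HCl then cleaves the silyl ether while the benzoates should survive.

**Compound list**
1 | glycerol carbonate, 4-(hydroxymethyl)-1,3-dioxolan-2-one (racemic) | OCC1COC(=O)O1 | starting material
2 | 2-oxo-1,3-dioxolane-4-carboxylic acid (racemic) | OC(=O)C1COC(=O)O1 | intermediate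
3 | 2-oxo-1,3-dioxolane-4-carbonyl chloride (racemic; not isolated) | ClC(=O)C1COC(=O)O1 | intermediate
4 | 5-chloro-2-oxo-1,3-dioxolane-4-carbonyl chloride (cis/trans mixture, racemic) | ClC(=O)C1OC(=O)OC1Cl | intermediate
5 | 3-(trimethylsilyl)oxazolidin-2-one | C[Si](C)(C)N1CCOC1=O | starting material
6 | 3-(5-chloro-2-oxo-1,3-dioxolane-4-carbonyl)oxazolidin-2-one (diastereomer mixture; not isolated) | O=C(N1CCOC1=O)C1OC(=O)OC1Cl | intermediate
7 | 3-(2-oxo-1,3-dioxole-4-carbonyl)oxazolidin-2-one | O=C(N1CCOC1=O)C1=COC(=O)O1 | intermediate
8 | (1E,3E)-buta-1,3-diene-1,4-diyl diacetate | CC(=O)O/C=C/C=C/OC(C)=O | starting material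
9 | cycloadduct: 1α,2α-cyclic carbonate, 3β- and 6β-acetates, 1β-acyl oxazolidinone | O=C1OCCN1C(=O)[C@]12[C@H](OC(C)=O)C=C[C@H](OC(C)=O)[C@H]1OC(=O)O2 | intermediate
10 | 3β,6β-diol with 1α,2α-carbonate and 1β-acyl oxazolidinone | O=C1OCCN1C(=O)[C@]12[C@H](O)C=C[C@H](O)[C@H]1OC(=O)O2 | intermediate
11 | 3β-silyl ether, 6β-alcohol (carbonate and imide as in 10) | O=C1OCCN1C(=O)[C@]12[C@H](O)C=C[C@H](O[Si](C)(C)C(C)(C)C)[C@H]1OC(=O)O2 | intermediate
12 | 3β-silyl ether, 6β-mesylate (carbonate and imide as in 10) | O=C1OCCN1C(=O)[C@]12[C@H](OS(C)(=O)=O)C=C[C@H](O[Si](C)(C)C(C)(C)C)[C@H]1OC(=O)O2 | intermediate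
13 | 1β-hydroxymethyl 1α,2α-carbonate with 3β-silyl ether and 6β-mesylate (not isolated) | OC[C@]12[C@H](OS(C)(=O)=O)C=C[C@H](O[Si](C)(C)C(C)(C)C)[C@H]1OC(=O)O2 | intermediate
14 | 1β-hydroxymethyl-1α,2α-diol with 3β-silyl ether and 6β-mesylate (not isolated) | OC[C@]1(O)[C@H](OS(C)(=O)=O)C=C[C@H](O[Si](C)(C)C(C)(C)C)[C@H]1O | intermediate
15 | 1α,6α-epoxy-1β-(hydroxymethyl)-3β-(tert-butyldimethylsilyloxy)cyclohex-4-en-2α-ol | OC[C@]12[C@@H](O2)C=C[C@H](O[Si](C)(C)C(C)(C)C)[C@H]1O | intermediate
16 | [2α-(benzoyloxy)-1α,6α-epoxy-3β-(tert-butyldimethylsilyloxy)cyclohex-4-en-1β-yl]methyl benzoate | O=C(OC[C@]12[C@@H](O2)C=C[C@H](O[Si](C)(C)C(C)(C)C)[C@H]1OC(=O)c1ccccc1)c1ccccc1 | intermediate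
17 | [2α-(benzoyloxy)-6β-chloro-1α-hydroxy-3β-(tert-butyldimethylsilyloxy)cyclohex-4-en-1β-yl]methyl benzoate (not isolated) | O=C(OC[C@]1(O)[C@H](Cl)C=C[C@H](O[Si](C)(C)C(C)(C)C)[C@H]1OC(=O)c1ccccc1)c1ccccc1 | intermediate
18 | [(1R,2R,3S,6R)-2-(benzoyloxy)-6-chloro-1,3-dihydroxycyclohex-4-en-1-yl]methyl benzoate | O=C(OC[C@]1(O)[C@H](Cl)C=C[C@H](O)[C@H]1OC(=O)c1ccccc1)c1ccccc1 | target

**Totals**
Total steps: 10. Longest linear sequence: 10 steps (1 → 18); 5 and 8 are commercial.

**Steps most likely to fail**

1. Step 4. The doubly oxygenated, trisubstituted dienophile may not be activated enough for the weak diene, or the diene may be consumed at the Lewis acid. The carbonate ring may take the endo position in place of the imide, or the facial selectivity may be low if the chelate is not s-cis. Fallback: run the cycloaddition without catalyst, the thermal Diels–Alder mode known for 8 with acrylic dienophiles and with vinylene carbonate. It sets out from 7 and 8 (toluene, 110–130 °C, sealed tube, radical inhibitor) and should give the imide-endo adduct as a racemate, that is 9 together with the mirror-image adduct F1. Any carbonate-endo isomer is removed by chromatography and the enantiomers are separated by preparative HPLC on a chiral stationary phase, so that the route is rejoined at 9.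

2. Step 6. The silylating agent may not discriminate enough between O3 and O6, and whenever O3 is free the C7 acyl group may pass from nitrogen to O3 (lactonisation with loss of oxazolidinone), in step 5 as well as here. Fallback: remove the imide before the diol is unveiled. Setting out from 9, NaBH4 in THF–H2O at 0 °C gives the C7 primary alcohol F2 with acetates and carbonate intact, and BzCl/pyridine converts it into the C7 benzoate F3. Methanolic HCl then removes the two acetates in the presence of benzoate and carbonate to give the 3β,6β-diol benzoate F4. TBSCl/imidazole in DMF, slow and sterically discriminating conditions that are safe once no acyl donor is left, gives the O3 silyl ether F5, and MsCl/Et3N gives the O6 mesylate F6. K2CO3 in MeOH cleaves benzoate and carbonate from F6 and closes the oxirane through 14, so that the route is rejoined at 15.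

3. Step 10. Chloride may attack C4 in a conjugate (SN2′) opening, the carbonyl of the O7 benzoate may take part at C6, or an acyl group may migrate under the acidic conditions. Fallback: open the oxirane before the benzoates are in place. Setting out from 15, Li2CuCl4 in THF at 0 °C (a known neutral conversion of epoxides into trans-chlorohydrins) gives the chlorohydrin triol F7. BzCl/pyridine then acylates its primary O7 and secondary O2 hydroxyls and leaves the tertiary one, so that the route is rejoined at 17, which is isolated and desilylated with methanolic HCl to 18.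

**Further compounds**
F1 | step 4 | mirror image of cycloadduct 9 | O=C1OCCN1C(=O)[C@@]12[C@@H](OC(C)=O)C=C[C@@H](OC(C)=O)[C@@H]1OC(=O)O2
F2 | step 6 | 3β,6β-diacetoxy-1β-(hydroxymethyl)cyclohex-4-ene-1α,2α-diyl carbonate | OC[C@]12[C@H](OC(C)=O)C=C[C@H](OC(C)=O)[C@H]1OC(=O)O2
F3 | step 6 | (3β,6β-diacetoxy-1α,2α-carbonyldioxycyclohex-4-en-1β-yl)methyl benzoate | O=C(OC[C@]12[C@H](OC(C)=O)C=C[C@H](OC(C)=O)[C@H]1OC(=O)O2)c1ccccc1
F4 | step 6 | (3β,6β-dihydroxy-1α,2α-carbonyldioxycyclohex-4-en-1β-yl)methyl benzoate | O=C(OC[C@]12[C@H](O)C=C[C@H](O)[C@H]1OC(=O)O2)c1ccccc1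
F5 | step 6 | [3β-(tert-butyldimethylsilyloxy)-6β-hydroxy-1α,2α-carbonyldioxycyclohex-4-en-1β-yl]methyl benzoate | O=C(OC[C@]12[C@H](O)C=C[C@H](O[Si](C)(C)C(C)(C)C)[C@H]1OC(=O)O2)c1ccccc1
F6 | step 6 | [3β-(tert-butyldimethylsilyloxy)-6β-(methanesulfonyloxy)-1α,2α-carbonyldioxycyclohex-4-en-1β-yl]methyl benzoate | O=C(OC[C@]12[C@H](OS(C)(=O)=O)C=C[C@H](O[Si](C)(C)C(C)(C)C)[C@H]1OC(=O)O2)c1ccccc1
F7 | step 10 | 6β-chloro-1β-(hydroxymethyl)-3β-(tert-butyldimethylsilyloxy)cyclohex-4-ene-1α,2α-diol | OC[C@]1(O)[C@H](Cl)C=C[C@H](O[Si](C)(C)C(C)(C)C)[C@H]1O
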